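**Retrosynthetic overview**

1. The strategy rests on ring B: a benzene substituted at C1' (flavanone C2), C3' (prenyl, meta to C1'), C4' (oxygen) and C5', with the dimethylpyran ring D (O1'', C2'', C3'', C4'') fused on its C4'–C5' edge.
2. Key disconnection: C4'–C5', C2'–C3' and C1'–C6' are cut at once, back to the (2S)-2-ethynylchromanone 11 and the ynol-ether 1,7-diyne 21; Cp*RuCl(cod) joins them in a (2+2+2) cycloaddition that closes rings B and D together.
3. Ring D passes through that step as its C3''–C4'' hydrate (CH2–CH(OH)), because with the alkene in place the diyne would be an allyl alkynyl ether, a class that rearranges [3,3] to a ketene far below room temperature; dehydration afterwards gives the 2H-chromene.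
4. Ring order: ring A is bought with the acetophenone; ring C is closed as a chromone and C2 is set by copper-catalysed enantioselective alkynylation; rings B and D form in the key step; dehydration and MOM removal finish.
5. Diyne 21 comes from an acetate aldol on a silylpropynal, silylation, methyl Grignard addition, one-pot ynol ether formation with trichloroethylene and prenylation, then fluoride.

Key step: step 11

Remark on the chemistry: the antipode of the ligand in step 4 that leads to the 2S product is assumed to be identified in a trial run and used throughout.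

**Route**

Step 1
Reactants: 1 2,4-dihydroxyacetophenone; 2 prenyl bromide (1-bromo-3-methylbut-2-ene)
Product: 3 1-[2,4-dihydroxy-3-(3-methylbut-2-enyl)phenyl]ethanone
Conditions: KOH (10% aq.), 0 °C → rt; chromatography
Reagents that add atoms: none
Why: Phenoxide C-alkylation (electrophilic aromatic substitution) of the resorcinol dianion in water is known to place the prenyl group at C3 between the two oxygens, with the 5-prenyl and O-prenyl isomers as separable by-products, which is tolerable at the first step.

Step 2
Reactants: 3 1-[2,4-dihydroxy-3-(3-methylbut-2-enyl)phenyl]ethanone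
Product: 4 1-[2-hydroxy-4-(methoxymethoxy)-3-(3-methylbut-2-enyl)phenyl]ethanone
Conditions: MOMCl, K2CO3, acetone, 0 °C → rt
Reagents that add atoms: chloromethyl methyl ether, COCCl
Why: Williamson etherification is selective for the 4-hydroxyl because the 2-hydroxyl is tied up in a hydrogen bond to the ketone and is far less nucleophilic.

Step 3
Reactants: 4 1-[2-hydroxy-4-(methoxymethoxy)-3-(3-methylbut-2-enyl)phenyl]ethanone
Product: 6 7-(methoxymethoxy)-8-(3-methylbut-2-enyl)-4H-chromen-4-one, via enaminone 5 (not isolated)
Conditions: DMF-DMA, toluene, 90 °C; then AcOH, 60 °C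
Reagents that add atoms: N,N-dimethylformamide dimethyl acetal, COC(OC)N(C)C
Why: Enaminone condensation of the methyl ketone followed by acid-promoted 6-endo oxa-Michael addition of the phenol and loss of dimethylamine is the standard chromone synthesis, and acetic acid is too weak to cleave the MOM ether or cyclise the prenyl group.

Step 4
Reactants: 6 7-(methoxymethoxy)-8-(3-methylbut-2-enyl)-4H-chromen-4-one; 7 trimethylsilylacetylene
Product: 10 (2S)-7-(methoxymethoxy)-8-(3-methylbut-2-enyl)-2-[(trimethylsilyl)ethynyl]chroman-4-one, via silyloxybenzopyrylium triflate 8 (not isolated), via silyl enol ether 9 (not isolated)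
Conditions: CuI (5 mol %), StackPhos (6 mol %, antipode matched to 2S), TBSOTf, iPr2NEt, toluene, −20 °C; then 1 M HCl, THF, 0 °C
Reagents that add atoms: none
Why: Copper-catalysed enantioselective alkynylation of chromones: the silyl triflate converts 6 into the planar benzopyrylium ion 8, the ligand-bound monovalent copper acetylide of 7 adds to C2 from the face left open by the ligand and thereby sets the C2 stereocentre, and brief dilute acid hydrolyses enol ether 9 without touching the MOM group.

Step 5
Reactants: 10 (2S)-7-(methoxymethoxy)-8-(3-methylbut-2-enyl)-2-[(trimethylsilyl)ethynyl]chroman-4-one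
Product: 11 (2S)-2-ethynyl-7-(methoxymethoxy)-8-(3-methylbut-2-enyl)chroman-4-one
Conditions: AgNO3 (10 mol %), acetone/H2O, rt, dark
Reagents that add atoms: none
Why: Silver-catalysed protodesilylation of a 1-trimethylsilylalkyne proceeds in neutral aqueous acetone, which avoids the base-induced retro-oxa-Michael ring opening that would racemise C2.

Step 6
Reactants: 12 ethyl acetate; 13 3-(triisopropylsilyl)prop-2-ynal
Product: 15 ethyl 3-hydroxy-5-(triisopropylsilyl)pent-4-ynoate (racemic), via lithium enolate 14 (not isolated)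
Conditions: LiN(iPr)2, THF, −78 °C; then 13, −78 °C; aq. NH4Cl
Reagents that add atoms: none
Why: Acetate aldol addition of a preformed lithium enolate to a non-enolisable ynal is dependable, and the new carbinol centre is left racemic on purpose because step 12 removes it.

Step 7
Reactants: 15 ethyl 3-hydroxy-5-(triisopropylsilyl)pent-4-ynoate
Product: 16 ethyl 3-(triisopropylsilyloxy)-5-(triisopropylsilyl)pent-4-ynoate (racemic)
Conditions: TIPSOTf, 2,6-lutidine, CH2Cl2, 0 °C
Reagents that add atoms: triisopropylsilyl trifluoromethanesulfonate, CC(C)[Si](OS(=O)(=O)C(F)(F)F)(C(C)C)C(C)C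
Why: Silylation of a secondary alcohol with a silyl triflate and 2,6-lutidine is routine, and the triisopropylsilyl group is chosen because it resists O-to-O silyl migration when the neighbouring tertiary alkoxide is made in step 9.

Step 8
Reactants: 16 ethyl 3-(triisopropylsilyloxy)-5-(triisopropylsilyl)pent-4-ynoate
Product: 17 2-methyl-4-(triisopropylsilyloxy)-6-(triisopropylsilyl)hex-5-yn-2-ol (racemic)
Conditions: MeMgBr (3 equiv), THF, 0 °C → rt; aq. NH4Cl
Reagents that add atoms: methylmagnesium bromide, C[Mg]Br
Why: Double Grignard addition to the ester builds the gem-dimethyl carbinol that becomes C2'' and O1'' of ring D.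

Step 9
Reactants: 17 2-methyl-4-(triisopropylsilyloxy)-6-(triisopropylsilyl)hex-5-yn-2-ol; 2 prenyl bromide
Product: 20 5-methyl-5-(5-methylhex-4-en-1-ynyloxy)-1-(triisopropylsilyl)hex-1-yn-3-yl triisopropylsilyl ether (racemic), via dichlorovinyl ether 18 (not isolated), via lithium alkynyl ether 19 (not isolated)
Conditions: KH, THF, 0 °C → rt; Cl2C=CHCl, −50 °C → rt; n-BuLi (2.3 equiv), −78 → −40 °C; then 2, CuBr·SMe2 (10 mol %), −78 → 0 °C; cold work-up, Et3N-deactivated silica
Reagents that add atoms: trichloroethylene, ClC=C(Cl)Cl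
Why: One-pot ynol ether synthesis from an alcohol and trichloroethylene: the potassium alkoxide adds to dichloroacetylene formed in situ to give 18, n-BuLi turns it by elimination and chlorine–lithium exchange into the lithium alkynyl ether 19, and copper-catalysed SN2 allylation with 2 attaches the future C3' prenyl group.

Step 10
Reactants: 20 5-methyl-5-(5-methylhex-4-en-1-ynyloxy)-1-(triisopropylsilyl)hex-1-yn-3-yl triisopropylsilyl ether
Product: 21 5-methyl-5-(5-methylhex-4-en-1-ynyloxy)hex-1-yn-3-ol (racemic)
Conditions: Bu4NF (2.5 equiv), THF, 0 °C → rt; kept below 25 °C; Et3N-deactivated silica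
Reagents that add atoms: none
Why: Fluoride-induced desilylation cleaves both the alkynyl C–Si and the O–Si bond, while the ynol ether, which is sensitive to acid and heat but not to base, survives at or below room temperature.

Step 11
Reactants: 21 5-methyl-5-(5-methylhex-4-en-1-ynyloxy)hex-1-yn-3-ol; 11 (2S)-2-ethynyl-7-(methoxymethoxy)-8-(3-methylbut-2-enyl)chroman-4-one
Product: 22 (2S)-2-[4-hydroxy-2,2-dimethyl-8-(3-methylbut-2-enyl)chroman-6-yl]-7-(methoxymethoxy)-8-(3-methylbut-2-enyl)chroman-4-one (mixture of C4'' epimers)
Conditions: Cp*RuCl(cod) (5–10 mol %), ClCH2CH2Cl, rt; slow addition of 21 to catalyst and 11 (1.5 equiv)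
Reagents that add atoms: none
Why: Proposed new method: Cp*RuCl(cod) sheds cyclooctadiene and couples the two alkynes of 21 oxidatively to a ruthenacyclopentadiene, which forms C4'–C5' and closes ring D as a six-membered oxacycle across the four-atom O1''–C2''–C3''–C4'' tether (favoured by the gem-dimethyl group); the terminal alkyne of 11 is then taken up at the unsubstituted C6' end, and ring expansion with reductive elimination forms C1'–C6' and C2'–C3' and closes ring B as the benzene ring. The closest known reaction type is the Cp*RuCl(cod)-catalysed (2+2+2) cycloaddition of 1,6- and 1,7-diynes carrying one terminal substituent with terminal alkynes, which gives the meta-substituted fused arenes at room temperature; what has not been shown is an alkynyl ether as one arm of the diyne, although its oxygen only makes C3' more electron-rich and should not block the coupling. No stereocentre is formed: C2 of 11 is a spectator under these neutral conditions, and the racemic carbinol carbon of 21 simply makes 22 a pair of epimers that converge in step 12. The selectivity needed is regiochemical, with the chromanone-bearing carbon bonding to C6' and the alkyne CH to C3', and it is secured by the prenyl group on C3', which keeps the bulky chromanone substituent at the far side of the metallacycle. Cross-coupling over homo-coupling is secured by slow addition of 21 to an excess of 11, the trisubstituted prenyl alkenes are too hindered to insert, and the temperature stays below the onset of retro-ene loss of the tertiary alkyl group from the ynol ether.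

Step 12
Reactants: 22 (2S)-2-[4-hydroxy-2,2-dimethyl-8-(3-methylbut-2-enyl)chroman-6-yl]-7-(methoxymethoxy)-8-(3-methylbut-2-enyl)chroman-4-one
Product: 23 (2S)-2-[2,2-dimethyl-8-(3-methylbut-2-enyl)-2H-chromen-6-yl]-7-(methoxymethoxy)-8-(3-methylbut-2-enyl)chroman-4-one
Conditions: Martin sulfurane (Ph2S[OC(CF3)2Ph]2), CH2Cl2, 0 °C → rt
Reagents that add atoms: none
Why: Martin sulfurane dehydration of a secondary benzylic alcohol goes through an alkoxysulfonium ion that loses a C3'' proton under non-acidic conditions, so both epimers give the conjugated 2H-chromene while the MOM ether, the prenyl groups and C2 are untouched.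

Step 13
Reactants: 23 (2S)-2-[2,2-dimethyl-8-(3-methylbut-2-enyl)-2H-chromen-6-yl]-7-(methoxymethoxy)-8-(3-methylbut-2-enyl)chroman-4-one
Product: 24 (2S)-2-[2,2-dimethyl-8-(3-methylbut-2-enyl)-2H-chromen-6-yl]-7-hydroxy-8-(3-methylbut-2-enyl)chroman-4-one (CNP0110366.1)
Conditions: 3 M aq. HCl, MeOH, 45 °C, stopped at full conversion
Reagents that add atoms: none
Why: Acid-catalysed acetal exchange with methanol removes the MOM group, and short exposure to dilute acid at moderate temperature is the usual way to unmask prenylated flavanones without cyclising the 8-prenyl group onto the 7-hydroxyl or opening ring C.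

**Compound list**

1 | 2,4-dihydroxyacetophenone | CC(=O)c1ccc(O)cc1O | starting material
2 | prenyl bromide | CC(C)=CCBr | starting material
3 | 1-[2,4-dihydroxy-3-(3-methylbut-2-enyl)phenyl]ethanone | CC(=O)c1ccc(O)c(CC=C(C)C)c1O | intermediate
4 | 1-[2-hydroxy-4-(methoxymethoxy)-3-(3-methylbut-2-enyl)phenyl]ethanone | CC(=O)c1ccc(OCOC)c(CC=C(C)C)c1O | intermediate
5 | (E)-3-(dimethylamino)-1-[2-hydroxy-4-(methoxymethoxy)-3-(3-methylbut-2-enyl)phenyl]prop-2-en-1-one (in situ) | CN(C)/C=C/C(=O)c1ccc(OCOC)c(CC=C(C)C)c1O | intermediate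
6 | 7-(methoxymethoxy)-8-(3-methylbut-2-enyl)-4H-chromen-4-one | O=c1ccoc2c1ccc(OCOC)c2CC=C(C)C | intermediate
7 | trimethylsilylacetylene | C#C[Si](C)(C)C | starting material
8 | 4-(tert-butyldimethylsilyloxy)-7-(methoxymethoxy)-8-(3-methylbut-2-enyl)chromenylium triflate (in situ) | CC(C)(C)[Si](C)(C)Oc1cc[o+]c2c1ccc(OCOC)c2CC=C(C)C.[O-]S(=O)(=O)C(F)(F)F | intermediate
9 | tert-butyldimethylsilyl enol ether of 10, (2S)-4-silyloxy-2H-chromene (in situ) | CC(C)(C)[Si](C)(C)OC1=C[C@@H](C#C[Si](C)(C)C)Oc2c1ccc(OCOC)c2CC=C(C)C | intermediate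
10 | (2S)-7-(methoxymethoxy)-8-(3-methylbut-2-enyl)-2-[(trimethylsilyl)ethynyl]chroman-4-one | O=C1C[C@@H](C#C[Si](C)(C)C)Oc2c1ccc(OCOC)c2CC=C(C)C | intermediate
11 | (2S)-2-ethynyl-7-(methoxymethoxy)-8-(3-methylbut-2-enyl)chroman-4-one | O=C1C[C@@H](C#C)Oc2c1ccc(OCOC)c2CC=C(C)C | intermediate
12 | ethyl acetate | CCOC(C)=O | starting material
13 | 3-(triisopropylsilyl)prop-2-ynal | O=CC#C[Si](C(C)C)(C(C)C)C(C)C | starting material
14 | lithium enolate of ethyl acetate (in situ) | [Li]OC(=C)OCC | intermediate
15 | ethyl 3-hydroxy-5-(triisopropylsilyl)pent-4-ynoate (racemic) | CCOC(=O)CC(O)C#C[Si](C(C)C)(C(C)C)C(C)C | intermediate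
16 | ethyl 3-(triisopropylsilyloxy)-5-(triisopropylsilyl)pent-4-ynoate (racemic) | CCOC(=O)CC(O[Si](C(C)C)(C(C)C)C(C)C)C#C[Si](C(C)C)(C(C)C)C(C)C | intermediate
17 | 2-methyl-4-(triisopropylsilyloxy)-6-(triisopropylsilyl)hex-5-yn-2-ol (racemic) | CC(C)(O)CC(O[Si](C(C)C)(C(C)C)C(C)C)C#C[Si](C(C)C)(C(C)C)C(C)C | intermediate
18 | (E)-1,2-dichlorovinyl ether of 17 (in situ) | Cl/C=C(/Cl)OC(C)(C)CC(O[Si](C(C)C)(C(C)C)C(C)C)C#C[Si](C(C)C)(C(C)C)C(C)C | intermediate
19 | lithium alkynyl ether, lithioethynyl ether of 17 (in situ) | [Li]C#COC(C)(C)CC(O[Si](C(C)C)(C(C)C)C(C)C)C#C[Si](C(C)C)(C(C)C)C(C)C | intermediate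
20 | 5-methyl-5-(5-methylhex-4-en-1-ynyloxy)-1-(triisopropylsilyl)hex-1-yn-3-yl triisopropylsilyl ether (racemic) | CC(C)=CCC#COC(C)(C)CC(O[Si](C(C)C)(C(C)C)C(C)C)C#C[Si](C(C)C)(C(C)C)C(C)C | intermediate
21 | 5-methyl-5-(5-methylhex-4-en-1-ynyloxy)hex-1-yn-3-ol (racemic) | CC(C)=CCC#COC(C)(C)CC(O)C#C | intermediate
22 | (2S)-2-[4-hydroxy-2,2-dimethyl-8-(3-methylbut-2-enyl)chroman-6-yl]-7-(methoxymethoxy)-8-(3-methylbut-2-enyl)chroman-4-one (C4'' epimers) | O=C1C[C@@H](c2cc(CC=C(C)C)c3OC(C)(C)CC(O)c3c2)Oc2c1ccc(OCOC)c2CC=C(C)C | intermediate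
23 | (2S)-2-[2,2-dimethyl-8-(3-methylbut-2-enyl)-2H-chromen-6-yl]-7-(methoxymethoxy)-8-(3-methylbut-2-enyl)chroman-4-one | O=C1C[C@@H](c2cc(CC=C(C)C)c3OC(C)(C)C=Cc3c2)Oc2c1ccc(OCOC)c2CC=C(C)C | intermediate
24 | (2S)-2-[2,2-dimethyl-8-(3-methylbut-2-enyl)-2H-chromen-6-yl]-7-hydroxy-8-(3-methylbut-2-enyl)chroman-4-one | CC(C)=CCc1cc([C@@H]2CC(=O)c3ccc(O)c(CC=C(C)C)c3O2)cc2c1OC(C)(C)C=C2 | target

**Step count**

Total: 13 steps. Longest linear sequence: 8 steps (steps 1–5 or steps 6–10, followed by steps 11–13).

**Steps most likely to fail**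

Step 11 (the labelled step). Oxidative coupling of the electron-rich alkynyl ether with the distant terminal alkyne across a four-atom tether may be slower than self-trimerisation of 11 or than ruthenium-induced breakdown of the ynol ether, and 11 may be taken up in the opposite orientation. The fallback uses known chemistry, sets out from chromone 6 and returns at 23; it builds ring B with ring D beforehand and joins it to ring C by enantioselective conjugate arylation. Sodium 4-bromophenoxide (NaH, toluene) is C-prenylated at the ortho position with 2 to give 4-bromo-2-(3-methylbut-2-enyl)phenol F1. Chromene annulation of F1 with 3-methylbut-2-enal (PhB(OH)2, AcOH, toluene, reflux; ortho-quinone methide formation and 6π electrocyclisation) gives 6-bromo-2,2-dimethyl-8-(3-methylbut-2-enyl)-2H-chromene F2. Bromine–lithium exchange (n-BuLi, THF, −78 °C), B(OiPr)3 and aqueous work-up give [2,2-dimethyl-8-(3-methylbut-2-enyl)-2H-chromen-6-yl]boronic acid F3. Addition of F3 to 6 under divalent palladium catalysis (Pd(OCOCF3)2, t-BuPyOx of the antipode that gives 2S, NH4PF6, H2O, ClCH2CH2Cl, 60 °C) should give 23 directly, and step 13 follows unchanged.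

Step 9. The hindered tertiary potassium alkoxide may add sluggishly to dichloroacetylene, silyl transfer may compete while the alkoxide waits, and the one-pot sequence leaves no point at which to correct either. The fallback sets out from 17 and returns at 20; it replaces alkoxide vinylation by carbonyl olefination. Formylation of 17 (acetic formic anhydride, pyridine, DMAP) gives 2-methyl-4-(triisopropylsilyloxy)-6-(triisopropylsilyl)hex-5-yn-2-yl formate F4. Dibromo-olefination of the formate (CBr4, PPh3, CH2Cl2) gives the 2,2-dibromovinyl ether F5. n-BuLi (2 equiv, THF, −78 °C) converts F5 by bromine–lithium exchange and Fritsch–Buttenberg–Wiechell rearrangement into the lithium alkynyl ether 19, which is allylated with 2 as before to 20.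

Step 4. Facial discrimination at the benzopyrylium ion of this 7-alkoxy-8-alkyl chromone may be insufficient, and the silyl triflate may attack the aryl MOM ether. The fallback sets out from 4 and returns at 10; it avoids the silyl triflate and secures the configuration by resolution. The dianion of 4 (LiN(iPr)2, 2.2 equiv, THF, −78 °C) adds to 3-(trimethylsilyl)prop-2-ynal to give racemic 3-hydroxy-1-[2-hydroxy-4-(methoxymethoxy)-3-(3-methylbut-2-enyl)phenyl]-5-(trimethylsilyl)pent-4-yn-1-one F6. Intramolecular Mitsunobu etherification (PPh3, DIAD, THF, 0 °C) closes ring C to racemic 7-(methoxymethoxy)-8-(3-methylbut-2-enyl)-2-[(trimethylsilyl)ethynyl]chroman-4-one F7. Preparative chromatography of F7 on a chiral stationary phase should deliver the 2S enantiomer 10.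

**Further compounds**

F1 | step 11 | 4-bromo-2-(3-methylbut-2-enyl)phenol | CC(C)=CCc1cc(Br)ccc1O
F2 | step 11 | 6-bromo-2,2-dimethyl-8-(3-methylbut-2-enyl)-2H-chromene | CC(C)=CCc1cc(Br)cc2c1OC(C)(C)C=C2
F3 | step 11 | [2,2-dimethyl-8-(3-methylbut-2-enyl)-2H-chromen-6-yl]boronic acid | CC(C)=CCc1cc(B(O)O)cc2c1OC(C)(C)C=C2
F4 | step 9 | 2-methyl-4-(triisopropylsilyloxy)-6-(triisopropylsilyl)hex-5-yn-2-yl formate | O=COC(C)(C)CC(O[Si](C(C)C)(C(C)C)C(C)C)C#C[Si](C(C)C)(C(C)C)C(C)C
F5 | step 9 | 2,2-dibromovinyl ether of 17 | BrC(Br)=COC(C)(C)CC(O[Si](C(C)C)(C(C)C)C(C)C)C#C[Si](C(C)C)(C(C)C)C(C)C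
F6 | step 4 | 3-hydroxy-1-[2-hydroxy-4-(methoxymethoxy)-3-(3-methylbut-2-enyl)phenyl]-5-(trimethylsilyl)pent-4-yn-1-one (racemic) | COCOc1ccc(C(=O)CC(O)C#C[Si](C)(C)C)c(O)c1CC=C(C)C
F7 | step 4 | 7-(methoxymethoxy)-8-(3-methylbut-2-enyl)-2-[(trimethylsilyl)ethynyl]chroman-4-one (racemic) | O=C1CC(C#C[Si](C)(C)C)Oc2c1ccc(OCOC)c2CC=C(C)C
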